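**Retrosynthetic overview**
- The C9–C11 bond is cut last (sp3–sp2 B‑alkyl Suzuki coupling), giving a decalin dienyl triflate and a 6‑vinyl‑perhydro‑1‑benzoxepin‑3‑one.
- The C6–CH2 bond of the benzoxepinone half is the key bond: it is made by an Eschenmoser–Claisen [3,3]‑sigmatropic rearrangement of a cis‑carveol‑type allylic alcohol, which sets C6 by chirality transfer and brings in the two‑carbon bridge. The following hydrogenation sets C7.
- That allylic alcohol comes from (S)‑carvone: C6 double alkylation (quaternary C5a), Criegee conversion of isopropenyl into the C9a–O bond, 7‑endo epoxide opening (oxepane), then Wharton 1,3‑transposition of the enone.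
- The decalin half comes from (R)‑carvone: C6 double alkylation (C10), radical closure of ring A from isopropenyl onto an aldehyde (3‑OH and gem‑dimethyl), then dienolate triflation (6,8‑diene).
- Ring order: carvone ring → ring A (decalin half); carvone ring → oxepane (other half); the two bicycles are joined in the last step.

Conventions and one assumption: the decalin half uses drimane locants (C1–C10, bridge C11–C12) and the other half 1‑benzoxepine locants (O1…C9a). The oxirane CH formed in step 8 (later C3 of the benzoxepine) is carried as an inconsequential epimer mixture (written without descriptor) until it becomes the ketone in step 20.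

**Route**

Step 1
Reactants: 1 (R)-(−)-carvone
Product: 3 6-methylcarvone (C6 epimers), via lithium dienolate 2 (not isolated)
Conditions: LDA, THF, −78 °C; MeI, −78 → 0 °C
Reagents that add atoms: iodomethane CI
Why: Kinetic α′-deprotonation and SN2 methylation of the cross-conjugated enolate (enolate alkylation); the new C6 centre is epimeric but is planarised again in step 2.

Step 2
Reactants: 3 6-methylcarvone
Product: 5 6-allyl-6-methylcarvone (allyl trans to isopropenyl), via lithium dienolate 4 (not isolated)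
Conditions: LDA, THF, −78 °C; allyl bromide, −78 → 0 °C
Reagents that add atoms: allyl bromide C=CCBr
Why: Enolate alkylation of the tetrasubstituted dienolate on the face anti to the C5 isopropenyl group, so the quaternary centre (future C10) carries methyl cis and allyl trans to isopropenyl (substrate control by the carvone stereocentre).

Step 3
Reactants: 5 6-allyl-6-methylcarvone
Product: 6 keto aldehyde
Conditions: PdCl2(PhCN)2 (10 mol %), CuCl2·2H2O (10 mol %), AgNO2 (5 mol %), O2 (1 atm), t-BuOH/MeNO2 15:1, 23 °C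
Reagents that add atoms: dioxygen O=O
Why: Nitrite-modified aldehyde-selective (anti-Markovnikov) Wacker oxidation reacts only at the monosubstituted alkene, leaving the 1,1-disubstituted isopropenyl group and the enone alone; no stereocentre is affected.

Step 4
Reactants: 6 keto aldehyde
Product: 7 trans-decalin hydroxy enone
Conditions: Fe(acac)3 (30 mol %), PhSiH3 (2.5 equiv), EtOH, 60 °C
Reagents that add atoms: none
Why: Iron-hydride hydrogen-atom transfer turns the isopropenyl group into a tertiary radical that adds 6-exo to the aldehyde (radical cyclisation) through a chair transition state, where the trans-disposed tethers give the trans-decalin, the pseudo-equatorial carbonyl oxygen gives the 3β (3S) alcohol and the former CH2 becomes the second C4 methyl.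

Step 5
Reactants: 7 trans-decalin hydroxy enone
Product: 11 hydroxy dienyl triflate, via TMS ether 8 (not isolated), via potassium dienolate 9 (not isolated), via silylated triflate 10 (not isolated)
Conditions: KHMDS (1.05 equiv), THF, −78 °C; TMSCl (1.0 equiv); KHMDS (1.2 equiv), −78 → −40 °C; PhNTf2, −78 → 0 °C; 1 M HCl work-up
Reagents that add atoms: N-phenylbis(trifluoromethanesulfonimide) O=S(=O)(N(c1ccccc1)S(=O)(=O)C(F)(F)F)C(F)(F)F
Why: After transient O-silylation, γ-deprotonation (α′ is quaternary) gives the linear dienolate, whose O-triflation (enol triflate formation) fixes the 6,8-diene; the acidic work-up removes the silyl group and no stereocentre is touched.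

Step 6
Reactants: 12 (S)-(+)-carvone
Product: 14 ent-6-methylcarvone (C6 epimers), via lithium dienolate 13 (not isolated)
Conditions: LDA, THF, −78 °C; MeI, −78 → 0 °C
Reagents that add atoms: iodomethane CI
Why: Same kinetic enolate alkylation as step 1 in the enantiomeric series; the C6 epimer mixture is irrelevant.

Step 7
Reactants: 14 ent-6-methylcarvone
Product: 16 6-homoprenyl-6-methylcarvone (chain trans to isopropenyl), via lithium dienolate 15 (not isolated)
Conditions: LDA, THF, −78 °C; 5-bromo-2-methylpent-2-ene, DMPU, Bu4NI (cat.), −78 → 23 °C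
Reagents that add atoms: 5-bromo-2-methylpent-2-ene CC(C)=CCCBr
Why: Enolate alkylation anti to the isopropenyl group gives the quaternary centre (future C5a) with methyl cis and the chain trans to the carbon that will carry the ring oxygen.

Step 8
Reactants: 16 6-homoprenyl-6-methylcarvone
Product: 17 side-chain epoxide
Conditions: mCPBA (1.05 equiv), NaHCO3, CH2Cl2, 0 °C
Reagents that add atoms: 3-chloroperoxybenzoic acid O=C(OO)c1cccc(Cl)c1
Why: Prilezhaev epoxidation is fastest at the electron-rich trisubstituted alkene (isopropenyl and enone react far more slowly); the oxirane CH centre forms unselectively but ends as the C3 ketone.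

Step 9
Reactants: 17 side-chain epoxide
Product: 20 epoxy acetate, via methoxy hydroperoxide 18 (not isolated), via peracetate 19 (not isolated)
Conditions: O3, CH2Cl2/MeOH 4:1, −78 °C (Sudan III end point); Ac2O, Et3N, DMAP, 0 → 40 °C
Reagents that add atoms: ozone [O-][O+]=O; methanol CO
Why: Ozonolysis in methanol cleaves only the isopropenyl group, and acetylation of the α-methoxy hydroperoxide triggers the Criegee rearrangement (1,2-shift of the ring carbon to oxygen with retention), so the carvone stereocentre becomes the C9a–O stereocentre.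

Step 10
Reactants: 20 epoxy acetate
Product: 21 hydroxy epoxide
Conditions: K2CO3, MeOH, 0 °C
Reagents that add atoms: none
Why: Transesterification (methanolysis) frees the secondary alcohol; the α-carbon is quaternary so β-elimination is impossible, and the low temperature suppresses retro-aldol cleavage.

Step 11
Reactants: 21 hydroxy epoxide
Product: 22 trans-fused oxepanol enone
Conditions: CSA (0.2 equiv), CH2Cl2, 0 °C
Reagents that add atoms: none
Why: Acid-catalysed intramolecular epoxide opening in which the alcohol attacks the tertiary, cation-stabilising oxirane carbon (7-endo), closing the trans-fused 2,2-dimethyloxepane with the C9a–O configuration unchanged.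

Step 12
Reactants: 22 trans-fused oxepanol enone
Product: 23 epoxy ketone
Conditions: 30% H2O2, NaOH, MeOH, 0 °C
Reagents that add atoms: hydrogen peroxide OO
Why: Weitz–Scheffer nucleophilic epoxidation by axial attack of hydroperoxide at the enone β-carbon, trans to the C9a–O bond; this configuration is erased in step 14.

Step 13
Reactants: 23 epoxy ketone
Product: 25 transposed allylic alcohol (8-OH trans to O1), via epoxy hydrazone 24 (not isolated)
Conditions: N2H4·H2O, AcOH (cat.), MeOH, 0 → 23 °C
Reagents that add atoms: none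
Why: Wharton transposition, in which the hydrazone opens the epoxide to a vinyl diazene that loses N2, moving the alkene to C6=C7 and leaving the C8 carbinol with its C–O bond intact.

Step 14
Reactants: 25 transposed allylic alcohol
Product: 26 transposed enone
Conditions: MnO2, CH2Cl2, 23 °C
Reagents that add atoms: none
Why: MnO2 oxidises only the allylic alcohol (the hindered saturated C3 carbinol is untouched), giving the 1,3-transposed enone.

Step 15
Reactants: 26 transposed enone
Product: 27 cis allylic alcohol (8-OH cis to O1)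
Conditions: NaBH4, CeCl3·7H2O, MeOH, −78 °C
Reagents that add atoms: none
Why: Luche 1,2-reduction with axial hydride delivery gives the pseudo-equatorial alcohol cis to the C9a oxygen, just as carvone gives cis-carveol (substrate control).

Step 16
Reactants: 27 cis allylic alcohol
Product: 29 unsaturated amide, via ketene N,O-acetal 28 (not isolated)
Conditions: MeC(OMe)2NMe2 (5 equiv), xylene, 140 °C (MeOH distilled off)
Reagents that add atoms: N,N-dimethylacetamide dimethyl acetal CC(OC)(OC)N(C)C
Why: Eschenmoser–Claisen [3,3]-sigmatropic rearrangement (key step), in which suprafacial 1,3-chirality transfer turns the C8–O bond into the C6–CH2 bond on the same face, cis to the angular methyl and next to the quaternary centre, and installs the two-carbon bridge.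

Step 17
Reactants: 29 unsaturated amide
Product: 30 saturated amide
Conditions: H2 (1 atm), 10% Pd/C, EtOAc, 23 °C
Reagents that add atoms: none
Why: Heterogeneous syn-hydrogenation from the face opposite to the axial 5a-methyl and the C6 side chain sets the axial 7-methyl cis to both.

Step 18
Reactants: 30 saturated amide
Product: 31 amino alcohol
Conditions: LiAlH4, THF, reflux
Reagents that add atoms: none
Why: LiAlH4 reduction of the tertiary amide to the amine; the free alcohol is only deprotonated and recovered on work-up.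

Step 19
Reactants: 31 amino alcohol
Product: 33 vinyl alcohol, via amine N-oxide 32 (not isolated)
Conditions: mCPBA, CH2Cl2, 0 °C; then toluene, 110 °C
Reagents that add atoms: none
Why: Cope elimination (syn Ei) of the N-oxide, whose only β-hydrogens sit on the bridge CH2, gives the terminal vinyl group without touching C6.

Step 20
Reactants: 33 vinyl alcohol
Product: 34 vinyl oxepanone
Conditions: Dess–Martin periodinane, NaHCO3, CH2Cl2, 23 °C
Reagents that add atoms: none
Why: Dess–Martin oxidation converts both C3 carbinol epimers into the single oxepan-3-one.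

Step 21
Reactants: 34 vinyl oxepanone; 11 hydroxy dienyl triflate
Product: 36 target CNP0106412.1, via B-alkyl-9-BBN 35 (not isolated)
Conditions: 9-BBN, THF, 0 → 23 °C; then 11, Pd(dppf)Cl2 (10 mol %), AsPh3, Cs2CO3, DMF/THF/H2O, 50 °C
Reagents that add atoms: none
Why: Anti-Markovnikov hydroboration of the only alkene (the hindered ketone reacts far more slowly with 9-BBN) followed by B-alkyl Suzuki–Miyaura coupling joins the sp3 carbon to the dienyl triflate with the diene intact; no stereocentre is involved.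

**Compound list**

1 | (R)-(−)-carvone, (5R)-2-methyl-5-(prop-1-en-2-yl)cyclohex-2-en-1-one | CC1=CC[C@H](CC1=O)C(C)=C | starting material
2 | lithium cross-conjugated dienolate of 1 (enolised towards C6) | CC1=CC[C@H](C=C1[O-])C(C)=C.[Li+] | intermediate
3 | (5R)-2,6-dimethyl-5-(prop-1-en-2-yl)cyclohex-2-en-1-one, C6 epimer mixture | CC1=CC[C@H](C(C)C1=O)C(C)=C | intermediate
4 | lithium dienolate of 3 (tetrasubstituted C1=C6 enolate) | CC1=CC[C@H](C(C)=C1[O-])C(C)=C.[Li+] | intermediate
5 | (5S,6S)-2,6-dimethyl-6-(prop-2-en-1-yl)-5-(prop-1-en-2-yl)cyclohex-2-en-1-one (allyl trans, methyl cis to isopropenyl) | C=CC[C@]1(C)C(=O)C(C)=CC[C@H]1C(C)=C | intermediate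
6 | 3-[(1S,6S)-1,3-dimethyl-2-oxo-6-(prop-1-en-2-yl)cyclohex-3-en-1-yl]propanal | O=CCC[C@]1(C)C(=O)C(C)=CC[C@H]1C(C)=C | intermediate
7 | (4aS,6S,8aS)-6-hydroxy-2,5,5,8a-tetramethyl-4a,5,6,7,8,8a-hexahydronaphthalen-1(4H)-one (trans-fused, 3β-OH in drimane numbering) | CC1=CC[C@H]2C(C)(C)[C@@H](O)CC[C@]2(C)C1=O | intermediate
8 | trimethylsilyl ether of 7 | CC1=CC[C@H]2C(C)(C)[C@@H](O[Si](C)(C)C)CC[C@]2(C)C1=O | intermediate
9 | potassium linear dienolate of 8 (O–C9=C8–C7=C6) | CC1=C([O-])[C@@]2(C)CC[C@H](O[Si](C)(C)C)C(C)(C)[C@@H]2C=C1.[K+] | intermediate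
10 | trimethylsilyl ether of 11 | CC1=C(OS(=O)(=O)C(F)(F)F)[C@@]2(C)CC[C@H](O[Si](C)(C)C)C(C)(C)[C@@H]2C=C1 | intermediate
11 | (2S,4aS,8aS)-2-hydroxy-1,1,4a,6-tetramethyl-1,2,3,4,4a,8a-hexahydronaphthalen-5-yl trifluoromethanesulfonate | CC1=C(OS(=O)(=O)C(F)(F)F)[C@@]2(C)CC[C@H](O)C(C)(C)[C@@H]2C=C1 | intermediate
12 | (S)-(+)-carvone, (5S)-2-methyl-5-(prop-1-en-2-yl)cyclohex-2-en-1-one | CC1=CC[C@@H](CC1=O)C(C)=C | starting material
13 | lithium cross-conjugated dienolate of 12 | CC1=CC[C@@H](C=C1[O-])C(C)=C.[Li+] | intermediate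
14 | (5S)-2,6-dimethyl-5-(prop-1-en-2-yl)cyclohex-2-en-1-one, C6 epimer mixture | CC1=CC[C@@H](C(C)C1=O)C(C)=C | intermediate
15 | lithium dienolate of 14 | CC1=CC[C@@H](C(C)=C1[O-])C(C)=C.[Li+] | intermediate
16 | (5R,6R)-2,6-dimethyl-6-(4-methylpent-3-en-1-yl)-5-(prop-1-en-2-yl)cyclohex-2-en-1-one (chain trans, methyl cis to isopropenyl) | CC(C)=CCC[C@@]1(C)C(=O)C(C)=CC[C@@H]1C(C)=C | intermediate
17 | (5R,6R)-6-[2-(3,3-dimethyloxiran-2-yl)ethyl]-2,6-dimethyl-5-(prop-1-en-2-yl)cyclohex-2-en-1-one, oxirane epimers | CC1(C)OC1CC[C@@]1(C)C(=O)C(C)=CC[C@@H]1C(C)=C | intermediate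
18 | α-methoxy hydroperoxide from ozonolysis of 17 (2-hydroperoxy-2-methoxypropan-2-yl in place of isopropenyl) | CC1(C)OC1CC[C@@]1(C)C(=O)C(C)=CC[C@@H]1C(C)(OC)OO | intermediate
19 | peracetate of 18 | CC1(C)OC1CC[C@@]1(C)C(=O)C(C)=CC[C@@H]1C(C)(OC)OOC(C)=O | intermediate
20 | (1S,2R)-2-[2-(3,3-dimethyloxiran-2-yl)ethyl]-2,4-dimethyl-3-oxocyclohex-4-en-1-yl acetate, oxirane epimers | CC1(C)OC1CC[C@@]1(C)C(=O)C(C)=CC[C@@H]1OC(C)=O | intermediate
21 | (5S,6R)-6-[2-(3,3-dimethyloxiran-2-yl)ethyl]-5-hydroxy-2,6-dimethylcyclohex-2-en-1-one, oxirane epimers | CC1(C)OC1CC[C@@]1(C)C(=O)C(C)=CC[C@@H]1O | intermediate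
22 | (5aR,9aS)-3-hydroxy-2,2,5a,7-tetramethyl-3,4,5,5a,9,9a-hexahydro-1-benzoxepin-6(2H)-one (trans-fused, C3 epimers) | O=C1C(C)=CC[C@@H]2OC(C)(C)C(O)CC[C@@]12C | intermediate
23 | (5aR,9aS)-7,8-epoxy-3-hydroxy-2,2,5a,7-tetramethyloctahydro-1-benzoxepin-6(2H)-one, epoxide trans to the C9a–O bond, C3 epimers | O=C1[C@@]3(C)O[C@H]3C[C@@H]2OC(C)(C)C(O)CC[C@@]12C | intermediate
24 | hydrazone of 23 | NN=C1[C@@]3(C)O[C@H]3C[C@@H]2OC(C)(C)C(O)CC[C@@]12C | intermediate
25 | (5aS,8S,9aS)-2,2,5a,7-tetramethyl-2,3,4,5,5a,8,9,9a-octahydro-1-benzoxepine-3,8-diol (8-OH trans to O1, C3 epimers) | C1=C(C)[C@@H](O)C[C@@H]2OC(C)(C)C(O)CC[C@@]12C | intermediate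
26 | (5aS,9aS)-3-hydroxy-2,2,5a,7-tetramethyl-2,3,4,5,5a,9a-hexahydro-1-benzoxepin-8(9H)-one (C3 epimers) | C1=C(C)C(=O)C[C@@H]2OC(C)(C)C(O)CC[C@@]12C | intermediate
27 | (5aS,8R,9aS)-2,2,5a,7-tetramethyl-2,3,4,5,5a,8,9,9a-octahydro-1-benzoxepine-3,8-diol (8-OH cis to O1, C3 epimers) | C1=C(C)[C@H](O)C[C@@H]2OC(C)(C)C(O)CC[C@@]12C | intermediate
28 | ketene N,O-acetal of 27 (8-O–C(=CH2)NMe2) | C1=C(C)[C@H](OC(=C)N(C)C)C[C@@H]2OC(C)(C)C(O)CC[C@@]12C | intermediate
29 | 2-[(5aS,6R,9aS)-3-hydroxy-2,2,5a,7-tetramethyl-2,3,4,5,5a,6,9,9a-octahydro-1-benzoxepin-6-yl]-N,N-dimethylacetamide (side chain cis to 5a-Me, C3 epimers) | CN(C)C(=O)C[C@@H]1C(C)=CC[C@@H]2OC(C)(C)C(O)CC[C@@]12C | intermediate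
30 | 2-[(5aS,6R,7R,9aS)-3-hydroxy-2,2,5a,7-tetramethyldecahydro-1-benzoxepin-6-yl]-N,N-dimethylacetamide (C3 epimers) | CN(C)C(=O)C[C@@H]1[C@H](C)CC[C@@H]2OC(C)(C)C(O)CC[C@@]12C | intermediate
31 | (5aS,6R,7R,9aS)-6-[2-(dimethylamino)ethyl]-2,2,5a,7-tetramethyldecahydro-1-benzoxepin-3-ol (C3 epimers) | CN(C)CC[C@@H]1[C@H](C)CC[C@@H]2OC(C)(C)C(O)CC[C@@]12C | intermediate
32 | N-oxide of 31 | C[N+](C)([O-])CC[C@@H]1[C@H](C)CC[C@@H]2OC(C)(C)C(O)CC[C@@]12C | intermediate
33 | (5aS,6R,7R,9aS)-6-ethenyl-2,2,5a,7-tetramethyldecahydro-1-benzoxepin-3-ol (C3 epimers) | C=C[C@@H]1[C@H](C)CC[C@@H]2OC(C)(C)C(O)CC[C@@]12C | intermediate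
34 | (5aS,6R,7R,9aS)-6-ethenyl-2,2,5a,7-tetramethyloctahydro-1-benzoxepin-3(2H)-one | C=C[C@@H]1[C@H](C)CC[C@@H]2OC(C)(C)C(=O)CC[C@@]12C | intermediate
35 | 9-{2-[(5aS,6R,7R,9aS)-2,2,5a,7-tetramethyl-3-oxodecahydro-1-benzoxepin-6-yl]ethyl}-9-borabicyclo[3.3.1]nonane | C1CCC2CCCC1B2CC[C@@H]1[C@H](C)CC[C@@H]2OC(C)(C)C(=O)CC[C@@]12C | intermediate
36 | CNP0106412.1, (5aS,6R,7R,9aS)-6-{2-[(4aR,6S,8aS)-6-hydroxy-2,5,5,8a-tetramethyl-4a,5,6,7,8,8a-hexahydronaphthalen-1-yl]ethyl}-2,2,5a,7-tetramethyloctahydro-1-benzoxepin-3(2H)-one | CC1=C(CC[C@@H]2[C@H](C)CC[C@@H]3OC(C)(C)C(=O)CC[C@]32C)[C@@]2(C)CC[C@H](O)C(C)(C)[C@@H]2C=C1 | target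

**Step count**
Total: 21 steps. Longest linear sequence: 16 steps (steps 6–21, from (S)-carvone); the decalin branch is 5 steps (1–5) and joins in step 21.

**Three steps most likely to fail, each with a fallback**

Step 4 (radical closure of ring A onto the aldehyde): the alkoxyl radical can re-open, the alkene can simply be reduced, and the C3 selectivity is not guaranteed. The fallback sets out from 3 and returns at 7. The enolate of 3 (LDA, THF, −78 °C) is added to acrylonitrile to give the cyanoethyl ketone F1 (cyanoethyl trans to isopropenyl). Under the same Fe(acac)3/PhSiH3 conditions the tertiary radical adds 6-exo to the nitrile, giving the cyclic ketimine F2, which is hydrolysed on acidic work-up to the trans-fused 3,9-dione F3. NaBH4 in MeOH at −40 °C then reduces only the saturated 3-ketone by axial attack (equatorial 3β-OH) and gives 7. C3 is thus set in a hydride reduction instead of in the C–C bond formation.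

Step 11 (7-endo against 6-exo epoxide opening): the tetrahydropyran from attack at the secondary oxirane carbon may compete. The fallback sets out from 21 and returns at 22. The oxirane is deoxygenated with Ph3P=Se/TFA in CH2Cl2 to the hydroxy alkene F4. Hg(OCOCF3)2 in MeCN at −20 °C (then aqueous NaCl) closes the ring by Markovnikov alkoxymercuration, with oxygen going to the tertiary carbon, to give the organomercurial chloride F5. Oxidative demercuration (NaBH4, O2, DMF, 0 °C) places the hydroxyl at C3 and gives 22. The regiochemistry is then dictated by the mercurinium ion and not by the epoxide.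

Step 21 (B-alkyl Suzuki coupling with a hindered dienyl triflate): slow transmetalation, triflate hydrolysis and β-hydride elimination are the risks. The fallback sets out from 34 and returns at 36. Radical anti-Markovnikov hydrobromination (HBr, dibenzoyl peroxide cat., hexane, 0 °C) gives the primary bromide F6. Zinc insertion (Zn dust, LiCl, THF, 50 °C) gives the alkylzinc bromide F7, which tolerates the ketone. Negishi coupling of F7 (2 equiv, to cover the free hydroxyl) with 11 (Pd(OAc)2, SPhos, THF/NMP, 40 °C) gives 36 without base or water.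

Further compounds
F1 | step 4 | 3-[(1S,6S)-1,3-dimethyl-2-oxo-6-(prop-1-en-2-yl)cyclohex-3-en-1-yl]propanenitrile | N#CCC[C@]1(C)C(=O)C(C)=CC[C@H]1C(C)=C
F2 | step 4 | (4aS,8aS)-6-imino-2,5,5,8a-tetramethyl-4a,5,6,7,8,8a-hexahydronaphthalen-1(4H)-one | CC1=CC[C@H]2C(C)(C)C(=N)CC[C@]2(C)C1=O
F3 | step 4 | (4aS,8aS)-2,5,5,8a-tetramethyl-4a,7,8,8a-tetrahydronaphthalene-1,6(4H,5H)-dione | CC1=CC[C@H]2C(C)(C)C(=O)CC[C@]2(C)C1=O
F4 | step 11 | (5S,6R)-5-hydroxy-2,6-dimethyl-6-(4-methylpent-3-en-1-yl)cyclohex-2-en-1-one | CC(C)=CCC[C@@]1(C)C(=O)C(C)=CC[C@@H]1O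
F5 | step 11 | chloro[(5aR,9aS)-2,2,5a,7-tetramethyl-6-oxo-2,3,4,5,5a,6,9,9a-octahydro-1-benzoxepin-3-yl]mercury | O=C1C(C)=CC[C@@H]2OC(C)(C)C([Hg]Cl)CC[C@@]12C
F6 | step 21 | (5aS,6R,7R,9aS)-6-(2-bromoethyl)-2,2,5a,7-tetramethyloctahydro-1-benzoxepin-3(2H)-one | BrCC[C@@H]1[C@H](C)CC[C@@H]2OC(C)(C)C(=O)CC[C@@]12C
F7 | step 21 | bromo{2-[(5aS,6R,7R,9aS)-2,2,5a,7-tetramethyl-3-oxodecahydro-1-benzoxepin-6-yl]ethyl}zinc | Br[Zn]CC[C@@H]1[C@H](C)CC[C@@H]2OC(C)(C)C(=O)CC[C@@]12C
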